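The unsubstituted benzo ring of the naphthoquinone (C4a, C5, C6, C7, C8, C8a) is disconnected by a retro-Diels–Alder cut through C4a–C5 and C8–C8a. In the forward sense (E)-1-acetoxybuta-1,3-diene adds across the only unsubstituted C=C of a 2-methyl-3-alkyl-1,4-benzoquinone that already carries the complete (2E,5S,7R,11R) side chain with its free C5′ hydroxyl. One operation closes the carbocycle; loss of acetic acid and oxidation then aromatise it. The quinone is assembled from farnesol (both methyl stereocentres by asymmetric hydrogenation, the carbinol by asymmetric propargylation) and a dimethoxybenzyl bromide through carboalumination and nickel-catalysed coupling.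

Key step: step 10

Assumption: commercial 1-acetoxybuta-1,3-diene is an E/Z mixture of which only the E isomer is expected to cycloadd, so it is used in excess; the descriptors 2′E,5′S,7′R,11′R were derived from the target SMILES and every structure below conforms to them.

Step 1
Reactants: 1 (2E,6E)-farnesol
Product: 2 (3R,7R)-3,7,11-trimethyldodecan-1-ol
Conditions: H2 (50 bar), [Ir(cod)(L*)][B(C6H3-3,5-(CF3)2)4] (1 mol%, L* = enantiopure bicyclic pyridine–phosphinite N,P ligand), CH2Cl2, rt
Reagents that add atoms: none
Why: Iridium-catalysed asymmetric hydrogenation of trisubstituted alkenes with a chiral N,P ligand should reduce all three C=C bonds, and because both stereogenic alkenes are E the single enantioface preference of the catalyst (its enantiomer chosen accordingly) should set C3 and C7 both as R under catalyst control, the free hydroxyl being tolerated.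

Step 2
Reactants: 2 (3R,7R)-3,7,11-trimethyldodecan-1-ol
Product: 3 (3R,7R)-3,7,11-trimethyldodecanal
Conditions: TEMPO (10 mol%), PhI(OAc)2 (1.1 equiv), CH2Cl2, rt
Reagents that add atoms: none
Why: The nitroxyl-catalysed oxidation of a primary alcohol should stop cleanly at the aldehyde, and the nearest stereocentre (C3) is β to the carbonyl and cannot epimerise.

Step 3
Reactants: 3 (3R,7R)-3,7,11-trimethyldodecanal; 4 allenylboronic acid pinacol ester (4,4,5,5-tetramethyl-2-(propa-1,2-dien-1-yl)-1,3,2-dioxaborolane)
Product: 6 (4S,6R,10R)-6,10,14-trimethylpentadec-1-yn-4-ol, via pinacol borate ester 5 (not isolated)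
Conditions: (R)-TRIP (10 mol%), 4 Å MS, toluene, 0 °C; aq. NaHCO3 work-up
Reagents that add atoms: none
Why: Chiral phosphoric acid-catalysed allenylboration (an SE2′ propargylation through a closed six-membered transition state) should give only the homopropargylic regioisomer, and the (R)-phosphate is expected to direct attack to the Re face of the aldehyde and so set C4 as S under catalyst control (the antipodal acid would be taken should the sense prove opposite), the remote methyl centres exerting no useful bias.

Step 4
Reactants: 6 (4S,6R,10R)-6,10,14-trimethylpentadec-1-yn-4-ol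
Product: 7 tert-butyldimethyl{[(4S,6R,10R)-6,10,14-trimethylpentadec-1-yn-4-yl]oxy}silane
Conditions: TBSCl, imidazole, DMF, rt
Reagents that add atoms: tert-butyldimethylsilyl chloride, CC(C)(C)[Si](C)(C)Cl
Why: Imidazole-promoted silylation of a secondary alcohol should mask the hydroxyl for the organoaluminium chemistry without touching the terminal alkyne or any stereocentre.

Step 5
Reactants: 8 2,3-dimethylhydroquinone (2,3-dimethylbenzene-1,4-diol)
Product: 9 1,4-dimethoxy-2,3-dimethylbenzene
Conditions: MeI (3 equiv), K2CO3, acetone, reflux, N2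
Reagents that add atoms: iodomethane, CI
Why: Williamson etherification of both phenols under nitrogen (to keep the hydroquinone from oxidising) should give the symmetrical dimethyl ether.

Step 6
Reactants: 9 1,4-dimethoxy-2,3-dimethylbenzene
Product: 10 2-(bromomethyl)-1,4-dimethoxy-3-methylbenzene
Conditions: NBS (0.95 equiv), AIBN (cat.), PhCF3, 80 °C
Reagents that add atoms: N-bromosuccinimide, O=C1CCC(=O)N1Br
Why: Wohl–Ziegler radical bromination in a non-polar solvent should favour the benzylic position over the ring, the two methyl groups are equivalent so only one monobromide can form, and a slight deficit of NBS together with the hindrance of the first CH2Br should limit dibromination.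

Step 7
Reactants: 7 tert-butyldimethyl{[(4S,6R,10R)-6,10,14-trimethylpentadec-1-yn-4-yl]oxy}silane; 10 2-(bromomethyl)-1,4-dimethoxy-3-methylbenzene
Product: 12 tert-butyl{[(2E,5S,7R,11R)-1-(3,6-dimethoxy-2-methylphenyl)-3,7,11,15-tetramethylhexadec-2-en-5-yl]oxy}dimethylsilane, via alkenyldimethylalane 11 (not isolated)
Conditions: Me3Al (2.5 equiv), Cp2ZrCl2 (0.25 equiv), CH2Cl2, 0 °C to rt; volatiles removed, THF; then 10, NiCl2(PPh3)2 (5 mol%)/n-BuLi (10 mol%, gives zerovalent nickel), 0 °C to rt
Reagents that add atoms: trimethylaluminium, C[Al](C)C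
Why: Zirconium-catalysed Negishi carboalumination should add methyl and aluminium syn across the terminal alkyne with methyl on the internal carbon, and nickel-catalysed cross-coupling of the alkenylalane with the benzylic bromide proceeds with retention, so the two events together fix the 2E trisubstituted alkene while the silyl ether is inert.

Step 8
Reactants: 12 tert-butyl{[(2E,5S,7R,11R)-1-(3,6-dimethoxy-2-methylphenyl)-3,7,11,15-tetramethylhexadec-2-en-5-yl]oxy}dimethylsilane
Product: 13 (2E,5S,7R,11R)-1-(3,6-dimethoxy-2-methylphenyl)-3,7,11,15-tetramethylhexadec-2-en-5-ol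
Conditions: Bu4NF, THF, 0 °C to rt
Reagents that add atoms: none
Why: Fluoride desilylation is carried out on the robust dimethoxyarene, so that no basic fluoride or acid has to be applied once a base- and acid-sensitive allyl quinone exists.

Step 9
Reactants: 13 (2E,5S,7R,11R)-1-(3,6-dimethoxy-2-methylphenyl)-3,7,11,15-tetramethylhexadec-2-en-5-ol
Product: 14 2-[(2E,5S,7R,11R)-5-hydroxy-3,7,11,15-tetramethylhexadec-2-en-1-yl]-3-methylcyclohexa-2,5-diene-1,4-dione (the 2-methyl-3-alkyl-1,4-benzoquinone)
Conditions: (NH4)2Ce(NO3)6 (2.5 equiv), MeCN/H2O 2:1, 0 °C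
Reagents that add atoms: water, O
Why: Oxidative demethylation of a 1,4-dimethoxyarene by tetravalent cerium (arene radical cation, ipso attack of water, loss of methanol) is fast at 0 °C and should leave the trisubstituted alkene and the secondary alcohol untouched.

Step 10
Reactants: 14 2-[(2E,5S,7R,11R)-5-hydroxy-3,7,11,15-tetramethylhexadec-2-en-1-yl]-3-methylcyclohexa-2,5-diene-1,4-dione; 15 (E)-1-acetoxybuta-1,3-diene
Product: 16 5-acetoxy-3-[(2E,5S,7R,11R)-5-hydroxy-3,7,11,15-tetramethylhexadec-2-en-1-yl]-2-methyl-4a,5,8,8a-tetrahydronaphthalene-1,4-dione (cis-fused; mixture with the 8-acetoxy regioisomer and of ring stereoisomers, used crude)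
Conditions: 15 (5 equiv), toluene, 80 °C, sealed tube, dark; then evaporation of solvent and excess 15
Reagents that add atoms: none
Why: The electron-poor C5=C6 bond of quinone 14 and the electron-rich diene 15 should combine in a concerted, suprafacial, normal-electron-demand [4+2] cycloaddition through an endo transition state, forming C4a–C5 and C8–C8a (naphthalene numbering) together. The closest known reaction type is the thermal Diels–Alder addition of 1-acyloxybutadienes to 2,3-dialkyl-1,4-benzoquinones at their unsubstituted double bond. The one new ring, the six-membered carbocycle C4a–C5–C6–C7–C8–C8a, is closed by intermolecular cycloaddition, the four diene carbons being annulated onto two quinone carbons. The new centres C4a, C8a and the acetoxy-bearing carbon arise cis-fused through suprafacial addition and endo-oriented through secondary orbital overlap, are not influenced by the distant side-chain centres, and need no control because aromatisation deletes all three. The selectivity that matters is site selectivity: the tetrasubstituted C2=C3 bond is sterically blocked and less electron-poor and the isolated trisubstituted chain alkene is no dienophile, so only C5=C6 should react, while the orientation of the acetoxy group is irrelevant. Neutral thermal conditions are chosen so that the free hydroxyl is not acetylated and the adduct does not enolise and reduce unreacted quinone.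

Step 11
Reactants: 16 5-acetoxy-3-[(2E,5S,7R,11R)-5-hydroxy-3,7,11,15-tetramethylhexadec-2-en-1-yl]-2-methyl-4a,5,8,8a-tetrahydronaphthalene-1,4-dione
Product: 18 2-[(2E,5S,7R,11R)-5-hydroxy-3,7,11,15-tetramethylhexadec-2-en-1-yl]-3-methylnaphthalene-1,4-dione, via naphthalene-1,4-diol 17 (not isolated)
Conditions: Et3N (2 equiv), CH2Cl2, rt, Ar; then Ag2O, MgSO4, rt, dark
Reagents that add atoms: none
Why: Triethylamine should enolise the cis-fused enedione and expel the acetate that sits β to a ring carbonyl (E1cB elimination, then tautomerisation), giving the same naphthalene-1,4-diol from every regio- and stereoisomer of the adduct, and Ag2O oxidation of that hydroquinone gives the quinone without affecting the side-chain stereocentres or the E alkene.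

Compound list
1 | (2E,6E)-farnesol | OC/C=C(\C)CC/C=C(\C)CCC=C(C)C | starting material
2 | (3R,7R)-3,7,11-trimethyldodecan-1-ol | OCC[C@H](C)CCC[C@H](C)CCCC(C)C | intermediate
3 | (3R,7R)-3,7,11-trimethyldodecanal | O=CC[C@H](C)CCC[C@H](C)CCCC(C)C | intermediate
4 | allenylboronic acid pinacol ester | C=C=CB1OC(C)(C)C(C)(C)O1 | starting material
5 | 4,4,5,5-tetramethyl-2-{[(4S,6R,10R)-6,10,14-trimethylpentadec-1-yn-4-yl]oxy}-1,3,2-dioxaborolane (not isolated) | C#CC[C@@H](OB1OC(C)(C)C(C)(C)O1)C[C@H](C)CCC[C@H](C)CCCC(C)C | intermediate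
6 | (4S,6R,10R)-6,10,14-trimethylpentadec-1-yn-4-ol | C#CC[C@@H](O)C[C@H](C)CCC[C@H](C)CCCC(C)C | intermediate
7 | tert-butyldimethyl{[(4S,6R,10R)-6,10,14-trimethylpentadec-1-yn-4-yl]oxy}silane | C#CC[C@@H](O[Si](C)(C)C(C)(C)C)C[C@H](C)CCC[C@H](C)CCCC(C)C | intermediate
8 | 2,3-dimethylhydroquinone | Cc1c(C)c(O)ccc1O | starting material
9 | 1,4-dimethoxy-2,3-dimethylbenzene | COc1ccc(OC)c(C)c1C | intermediate
10 | 2-(bromomethyl)-1,4-dimethoxy-3-methylbenzene | COc1ccc(OC)c(CBr)c1C | intermediate
11 | [(1E,4S,6R,10R)-4-{[tert-butyl(dimethyl)silyl]oxy}-2,6,10,14-tetramethylpentadec-1-en-1-yl]dimethylalane (not isolated) | C[Al](C)/C=C(\C)C[C@@H](O[Si](C)(C)C(C)(C)C)C[C@H](C)CCC[C@H](C)CCCC(C)C | intermediate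
12 | tert-butyl{[(2E,5S,7R,11R)-1-(3,6-dimethoxy-2-methylphenyl)-3,7,11,15-tetramethylhexadec-2-en-5-yl]oxy}dimethylsilane | COc1ccc(OC)c(C/C=C(\C)C[C@@H](O[Si](C)(C)C(C)(C)C)C[C@H](C)CCC[C@H](C)CCCC(C)C)c1C | intermediate
13 | (2E,5S,7R,11R)-1-(3,6-dimethoxy-2-methylphenyl)-3,7,11,15-tetramethylhexadec-2-en-5-ol | COc1ccc(OC)c(C/C=C(\C)C[C@@H](O)C[C@H](C)CCC[C@H](C)CCCC(C)C)c1C | intermediate
14 | 2-[(2E,5S,7R,11R)-5-hydroxy-3,7,11,15-tetramethylhexadec-2-en-1-yl]-3-methylcyclohexa-2,5-diene-1,4-dione | CC1=C(C/C=C(\C)C[C@@H](O)C[C@H](C)CCC[C@H](C)CCCC(C)C)C(=O)C=CC1=O | intermediate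
15 | (E)-1-acetoxybuta-1,3-diene | CC(=O)O/C=C/C=C | starting material
16 | 5-acetoxy-3-[(2E,5S,7R,11R)-5-hydroxy-3,7,11,15-tetramethylhexadec-2-en-1-yl]-2-methyl-4a,5,8,8a-tetrahydronaphthalene-1,4-dione (cis-fused, ring centres unassigned, one regioisomer drawn) | CC1=C(C/C=C(\C)C[C@@H](O)C[C@H](C)CCC[C@H](C)CCCC(C)C)C(=O)C2C(OC(C)=O)C=CCC2C1=O | intermediate
17 | 2-[(2E,5S,7R,11R)-5-hydroxy-3,7,11,15-tetramethylhexadec-2-en-1-yl]-3-methylnaphthalene-1,4-diol (not isolated) | Cc1c(C/C=C(\C)C[C@@H](O)C[C@H](C)CCC[C@H](C)CCCC(C)C)c(O)c2ccccc2c1O | intermediate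
18 | 2-[(2E,5S,7R,11R)-5-hydroxy-3,7,11,15-tetramethylhexadec-2-en-1-yl]-3-methylnaphthalene-1,4-dione | CC1=C(C/C=C(\C)C[C@@H](O)C[C@H](C)CCC[C@H](C)CCCC(C)C)C(=O)c2ccccc2C1=O | target

Total step count: 11. Longest linear sequence: 9 steps (steps 1–4 and 7–11); steps 5–6 form the arene branch.

Steps most likely to fail

Step 10. The cycloaddition to a doubly alkylated quinone may be slow, so that thermal cyclisation of the allyl quinone towards a chromenol, or premature enolisation of the adduct followed by redox exchange with unreacted 14, overtakes it. The fallback brings the benzo ring in ready-made and sets out from alkyne 7. Commercial menadione is chloromethylated (formaldehyde, HCl, AcOH) to 2-(chloromethyl)-3-methylnaphthalene-1,4-dione F1. Alane 11, generated from 7 as in step 7, is coupled with F1 under zerovalent nickel catalysis (NiCl2(PPh3)2/n-BuLi, THF) to give 2-{(2E,5S,7R,11R)-5-[(tert-butyldimethylsilyl)oxy]-3,7,11,15-tetramethylhexadec-2-en-1-yl}-3-methylnaphthalene-1,4-dione F2. HF·pyridine in THF then removes the silyl group, and the route is rejoined at target 18.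

Step 3. Facial discrimination in the allenylboration of an unbiased, β-branched aliphatic aldehyde may be incomplete, leaving a C4 epimer that is hard to remove. The fallback sets the carbinol by ketone hydrogenation and sets out from aldehyde 3. Roskamp homologation (ethyl diazoacetate, SnCl2, CH2Cl2) gives ethyl (5R,9R)-5,9,13-trimethyl-3-oxotetradecanoate F3. Noyori hydrogenation (RuCl2[(S)-BINAP], H2, EtOH) should give ethyl (3S,5R,9R)-3-hydroxy-5,9,13-trimethyltetradecanoate F4 under catalyst control. Silylation (TBSCl, imidazole) gives ethyl (3S,5R,9R)-3-[(tert-butyldimethylsilyl)oxy]-5,9,13-trimethyltetradecanoate F5. DIBAL-H at −78 °C gives (3S,5R,9R)-3-[(tert-butyldimethylsilyl)oxy]-5,9,13-trimethyltetradecanal F6. Ohira–Bestmann alkynylation (dimethyl (1-diazo-2-oxopropyl)phosphonate, K2CO3, MeOH) then returns to the route at alkyne 7.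

Step 7. Transfer of the alkenyl group from aluminium to nickel may be inefficient with the hindered, electron-rich benzylic bromide, so that homocoupling of 10 or methyl transfer from residual Me3Al takes over. The fallback separates the two events and reverses the polarity of the coupling; it sets out from alkyne 7 and bromide 10. Alane 11 is quenched with iodine (THF, −30 °C) to give tert-butyl{[(1E,4S,6R,10R)-1-iodo-2,6,10,14-tetramethylpentadec-1-en-4-yl]oxy}dimethylsilane F7. Bromide 10 is converted with zinc dust and LiCl in THF into (3,6-dimethoxy-2-methylbenzyl)zinc bromide F8. Negishi coupling of F7 with F8 (Pd(PPh3)4, zerovalent palladium, THF, rt) proceeds with retention and returns to the route at compound 12.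

Further compounds
F1 | step 10 | 2-(chloromethyl)-3-methylnaphthalene-1,4-dione | CC1=C(CCl)C(=O)c2ccccc2C1=O
F2 | step 10 | 2-{(2E,5S,7R,11R)-5-[(tert-butyldimethylsilyl)oxy]-3,7,11,15-tetramethylhexadec-2-en-1-yl}-3-methylnaphthalene-1,4-dione | CC1=C(C/C=C(\C)C[C@@H](O[Si](C)(C)C(C)(C)C)C[C@H](C)CCC[C@H](C)CCCC(C)C)C(=O)c2ccccc2C1=O
F3 | step 3 | ethyl (5R,9R)-5,9,13-trimethyl-3-oxotetradecanoate | CCOC(=O)CC(=O)C[C@H](C)CCC[C@H](C)CCCC(C)C
F4 | step 3 | ethyl (3S,5R,9R)-3-hydroxy-5,9,13-trimethyltetradecanoate | CCOC(=O)C[C@@H](O)C[C@H](C)CCC[C@H](C)CCCC(C)C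
F5 | step 3 | ethyl (3S,5R,9R)-3-[(tert-butyldimethylsilyl)oxy]-5,9,13-trimethyltetradecanoate | CCOC(=O)C[C@@H](O[Si](C)(C)C(C)(C)C)C[C@H](C)CCC[C@H](C)CCCC(C)C
F6 | step 3 | (3S,5R,9R)-3-[(tert-butyldimethylsilyl)oxy]-5,9,13-trimethyltetradecanal | O=CC[C@@H](O[Si](C)(C)C(C)(C)C)C[C@H](C)CCC[C@H](C)CCCC(C)C
F7 | step 7 | tert-butyl{[(1E,4S,6R,10R)-1-iodo-2,6,10,14-tetramethylpentadec-1-en-4-yl]oxy}dimethylsilane | I/C=C(\C)C[C@@H](O[Si](C)(C)C(C)(C)C)C[C@H](C)CCC[C@H](C)CCCC(C)C
F8 | step 7 | (3,6-dimethoxy-2-methylbenzyl)zinc bromide | COc1ccc(OC)c(C[Zn]Br)c1C
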